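Time was the gap to cross: the readings stopped at 3.00 h, and the question stood at 8.0 h.

| flask | substrate | acid | remark | time |
|---|---|---|---|---|
| delta | 0.050 M (fed, over 2.0 h) | 0.050 mM | the very flask that is asked about, followed so far |  |
| flask | 0.050 M (fed, over 2.0 h) | 0.0500 mM |  | 8.0 h |

delta run (percent of the substrate charged)

| time / h | substrate / % | target / % |
|---|---|---|
| 0.200 | 5 | 2 |
| 0.667 | 18 | 0 |
| 1.00 | 23 | 7 |
| 2.00 | 40 | 19 |
| 2.50 | 31 | 25 |
| 3.00 | 27 | 29 |

(standard deviation of a reading: 1.5 percentage points)

- part of the substrate that has reacted at 8.0 h
- pH of the solution at 8.0 h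

- acid is the free proton; pH is minus the decimal logarithm of its molar concentration
- what has gone from substrate into another species counts as reacted, even if it can come back
- percentages count the whole charge, also what has not yet gone in

Two numbers in the delta run did not go together. At 0.667 h a third of the charge had gone in, yet 15.4% of the charge read as neither substrate nor target. But between 2.00 h and 3.00 h, from a larger stock, the substrate reading fell by 13 percentage points.

The unseen share helped. It read 41.0% at 2.00 h and 44.0% at 3.00 h. I took it that something filled early and then held. So I set the early loss aside and replaced the curve after the feed by one mean slope: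

ln(40% / 27%) / (3.00 h − 2.00 h) = 0.393 h⁻¹

This is the tail constant: the mean pseudo-first-order fall of substrate after the feed, as read from the delta run. I checked the error that the mean makes at the middle reading:

40% × exp(−0.393 h⁻¹ × 0.500 h) = 32.9%, read 31%

That gap was 1.9 points against a scatter of 1.5 points, so I carried the constant on:

40% × exp(−0.393 h⁻¹ × 6.00 h) = 3.78% left

So I said 96.2% reacted. The forecast, holding that “a hidden intermediate lies between them”, gave 89% and pH 4.3. My figure stood above its 89%. No reading spoke of pH, so I had no pH of my own.

The flask gave 94.5% reacted and pH 4.02.

    substrate + acid → weak acid + acid + target (k = 79.1 M⁻¹ min⁻¹)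
    weak acid ⇌ conjugate base + acid, settled at all times (K = 1.30 × 10⁻⁶ M)
    substrate → weak acid + target (k = 0.00269 min⁻¹)
    substrate ⇌ dormant form (K = 0.916, k = 0.0928 min⁻¹)
    target ⇌ isomer of the product (K = 3.65, k = 0.00889 min⁻¹)
    crystals ⇌ weak acid, rate k6*(cs6 - [weak acid]) while solid is left; crystals form when [weak acid] > cs6 (solubility = 3.10 mM, k = 0.189 min⁻¹)

At 8.00 h the flask held substrate 5.49% beside dormant form 5.30%, a pair whose exchange by that step alone has a relaxation half-life of 0.0595 h, short against 8.0 h. For the same flask read at 5.0 h, the tail constant gave 12.3% substrate, and the flask held 14.0%.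

The earlier runs and the new flask are simulated for an exercise.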